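**Retrosynthetic overview**

1. Numbering: C1 = CO2H, C6–C9 = tetrahydrofuran carbons, C19 = lactone C=O, C20 = lactone OCH2. The last disconnections are the silicon protecting groups and the 5-ylidene pyranone: C16–C17 by Stille coupling of a C16 alkenylstannane with ethyl (Z)-3-iodoacrylate, O–C19 by lactonisation.
2. The (Z)-chloroalkene is cut at C11–C12: B-alkyl Suzuki coupling of the C9 vinyl group (C10=C11) with a 1,1-dichloro enyne that carries C12–C16 and C20.
3. C1–C3 come from a C4 aldehyde by Wittig olefination (C3=C4) and Arndt–Eistert homologation (C2).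
4. The plan turns on the tetrahydrofuran ring C6–C7–C8–C9–O. Its oxygen sits between C6 and C9, and C9 also holds the C10–C11 segment; with C10=C11 as an alkene, C9–C10–C11 is an allyl system that palladium can ionise from a C11 carbonate, so the O–C9 bond is cut back to a free C6 hydroxyl and an (E)-allylic carbonate.
5. That precursor maps onto 2-deoxy-D-glucose (sugar C1, C3, C4, C5, C6 = C9, C7, C6, C5, C4) plus a two-carbon ylide. Ring order: tetrahydrofuran (step 8), then pyranone (step 21).

Key step: step 8

Assumption: the (1S,2S) antipode of the bisphosphine is taken to be the one matched to the 9S vinyl centre of 11; if a trial run shows the opposite sense of induction, the (1R,2R) antipode is used in step 8 with nothing else changed.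

**Route**

Step 1
Reactants: 1 2-deoxy-D-glucose
Product: 3 2-deoxy-D-arabino-hexono-1,4-lactone, via 2-deoxy-D-arabino-hexono-1,5-lactone 2 (not isolated)
Conditions: Br2, H2O, rt, dark; then concentration from the aqueous acid, 40 °C
Reagents that add atoms: none
Why: Bromine-water oxidation of the aldose hemiacetal gives the 1,5-lactone, which translactonises under the acidic concentration to the five-membered 1,4-lactone, so that O4 (the later C6 oxygen) is singled out as the ring oxygen and no stereocentre is touched.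

Step 2
Reactants: 3 2-deoxy-D-arabino-hexono-1,4-lactone
Product: 4 5,6-O-isopropylidene lactone
Conditions: 2-methoxypropene, camphorsulfonic acid (cat.), DMF, 0 °C
Reagents that add atoms: 2-methoxypropene, COC(C)=C
Why: Kinetic acetalisation with the enol ether takes the terminal 5,6-diol as the dioxolane and leaves the 3-hydroxyl free, and the methanol-poor medium should avoid opening of the lactone.

Step 3
Reactants: 4 5,6-O-isopropylidene lactone
Product: 5 3-O-TBS-5,6-O-isopropylidene lactone
Conditions: TBSCl, imidazole, DMF, rt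
Reagents that add atoms: tert-butyldimethylsilyl chloride, CC(C)(C)[Si](C)(C)Cl
Why: Imidazole-promoted silyl ether formation at the only free hydroxyl (the later C7 oxygen) under conditions too mild for β-elimination from the lactone.

Step 4
Reactants: 5 3-O-TBS-5,6-O-isopropylidene lactone
Product: 6 lactol (anomeric mixture)
Conditions: i-Bu2AlH (1.1 equiv), CH2Cl2, −78 °C; aq. potassium sodium tartrate
Reagents that add atoms: none
Why: Partial reduction of a lactone by i-Bu2AlH stops at the lactol because the tetrahedral aluminate is stable at −78 °C.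

Step 5
Reactants: 6 lactol; 7 ethyl (triphenylphosphoranylidene)acetate
Product: 8 hydroxy (E)-enoate
Conditions: toluene, 80 °C
Reagents that add atoms: none
Why: Wittig olefination of the open hydroxy aldehyde tautomer with a stabilised ylide should give the (E)-enoate (C10=C11) and free the C6 hydroxyl, while the neutral non-polar medium disfavours oxa-Michael reclosure.

Step 6
Reactants: 8 hydroxy (E)-enoate
Product: 9 (E)-allylic diol
Conditions: i-Bu2AlH (3.5 equiv), CH2Cl2, −78 °C; aq. potassium sodium tartrate
Reagents that add atoms: none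
Why: 1,2-Reduction of the α,β-unsaturated ester by i-Bu2AlH gives the primary allylic alcohol without touching the alkene, the silyl ether or the acetonide.

Step 7
Reactants: 9 (E)-allylic diol
Product: 10 (E)-allylic methyl carbonate with free C6 hydroxyl
Conditions: ClCO2Me (1.05 equiv), pyridine, CH2Cl2, −30 °C
Reagents that add atoms: methyl chloroformate, COC(=O)Cl
Why: Chemoselective O-acylation (carbonate formation) at the unhindered primary allylic hydroxyl, the secondary C6 hydroxyl being shielded by the neighbouring silyl ether and dioxolane.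

Step 8
Reactants: 10 (E)-allylic methyl carbonate with free C6 hydroxyl
Product: 11 2,5-trans 2-vinyltetrahydrofuran (C7 OTBS, C4/C5 acetonide)
Conditions: Pd2(dba)3·CHCl3 (2.5 mol %), N,N'-[(1S,2S)-cyclohexane-1,2-diyl]bis[2-(diphenylphosphanyl)benzamide] (7.5 mol %), CH2Cl2, 0 °C to rt
Reagents that add atoms: none
Why: Ionisation of the primary methyl carbonate by the zerovalent palladium–bisphosphine complex expels CO2 and methoxide and leaves a cationic allyl complex spanning C9–C11; the methoxide takes the proton of the C6 hydroxyl and the oxygen adds to C9 on the face away from the metal, making the O–C9 bond. The closest known reaction type is the intramolecular Tsuji–Trost asymmetric allylic etherification of hydroxy allylic carbonates to 2-vinyltetrahydrofurans. The tetrahydrofuran closes in the 5-exo mode at the internal allyl terminus C9, the 7-endo alternative at C11 being disfavoured by the tether. The new centre C9 is set by the ligand: the two diastereomeric allyl complexes exchange by π–σ–π interconversion through the unsubstituted terminus C11 faster than they cyclise, and the chiral pocket should let the complex leading to the 9S vinyl centre, trans to the C6 substituent, close preferentially. The step needs 2,5-trans over 2,5-cis and attack by the C6 oxygen alone; the catalyst is meant to overrule the substrate bias, the C7 silyl ether and the C4/C5 acetonide leave C6–OH as the single nucleophile, and the (E)-alkene gives the syn allyl complex needed for clean equilibration.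

Step 9
Reactants: 11 2,5-trans 2-vinyltetrahydrofuran
Product: 12 C4,C5-diol
Conditions: AcOH/H2O (4:1), rt
Reagents that add atoms: none
Why: Acid hydrolysis of the terminal isopropylidene acetal is much faster than cleavage of the hindered secondary TBS ether on the ring.

Step 10
Reactants: 12 C4,C5-diol
Product: 13 tris-TBS ether
Conditions: TBSOTf (2.4 equiv), 2,6-lutidine, CH2Cl2, −78 to 0 °C
Reagents that add atoms: tert-butyldimethylsilyl triflate, CC(C)(C)[Si](C)(C)OS(=O)(=O)C(F)(F)F
Why: Silylation with the silyl triflate protects both the primary C4 and the hindered secondary C5 hydroxyl in one operation.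

Step 11
Reactants: 13 tris-TBS ether
Product: 14 C4 primary alcohol (C5, C7 OTBS)
Conditions: HF·pyridine, pyridine, THF, 0 °C
Reagents that add atoms: none
Why: Buffered HF·pyridine cleaves the primary silyl ether selectively because the two secondary TBS ethers react far more slowly.

Step 12
Reactants: 14 C4 primary alcohol
Product: 15 C4 aldehyde
Conditions: TEMPO (cat.), PhI(OAc)2, CH2Cl2, rt
Reagents that add atoms: none
Why: TEMPO-catalysed oxoammonium oxidation converts the primary alcohol to the aldehyde under non-basic conditions, so the α-silyloxy centre C5 should not epimerise.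

Step 13
Reactants: 15 C4 aldehyde; 16 ethyl 2-(triphenylphosphoranylidene)propanoate
Product: 17 (E)-2-methyl enoate
Conditions: toluene, 60 °C
Reagents that add atoms: none
Why: Wittig olefination with the α-methyl stabilised ylide should give the (E)-trisubstituted enoate, which fixes the C3=C4 geometry with the methyl group cis to C5 and the carboxyl carbon trans to it.

Step 14
Reactants: 17 (E)-2-methyl enoate
Product: 18 (E)-2-methyl enoic acid
Conditions: LiOH·H2O, THF/MeOH/H2O, 40 °C; then 1 M HCl to pH 4, 0 °C
Reagents that add atoms: lithium hydroxide, [Li+].[OH-]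
Why: Saponification of the ethyl ester, to which the silyl ethers and the vinyl tetrahydrofuran are inert.

Step 15
Reactants: 18 (E)-2-methyl enoic acid
Product: 20 α,β-unsaturated diazoketone, via acid chloride 19 (not isolated)
Conditions: 1-chloro-N,N,2-trimethylprop-1-en-1-amine, CH2Cl2, 0 °C to rt; then CH2N2 (excess), Et2O, 0 °C
Reagents that add atoms: diazomethane, C=[N+]=[N-]
Why: Neutral acid chloride formation followed by C-acylation of diazomethane is the first half of the Arndt–Eistert homologation, with excess diazomethane taking up the HCl so the silyl ethers are not exposed to acid.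

Step 16
Reactants: 20 α,β-unsaturated diazoketone
Product: 22 β,γ-unsaturated 2-(trimethylsilyl)ethyl ester, via vinylketene 21 (not isolated)
Conditions: AgO2CPh (cat.), Et3N, Me3SiCH2CH2OH, THF, −20 °C to rt, dark
Reagents that add atoms: 2-(trimethylsilyl)ethanol, C[Si](C)(C)CCO
Why: In the silver-catalysed Wolff rearrangement the alkenyl group migrates with its C3=C4 geometry intact to give the vinylketene, which the alcohol traps with α-protonation to the deconjugated β,γ-unsaturated ester, the diazo carbon becoming C2.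

Step 17
Reactants: 23 tert-butyldimethyl(prop-2-yn-1-yloxy)silane; 24 1,1,3-trichloroprop-1-ene
Product: 25 tert-butyl[(6,6-dichlorohex-5-en-2-yn-1-yl)oxy]dimethylsilane
Conditions: CuI, K2CO3, Bu4NI (cat.), DMF, rt
Reagents that add atoms: none
Why: Copper-mediated coupling of the terminal alkyne (as its copper acetylide) with the primary allylic chloride proceeds by SN2 displacement at CH2Cl, the dichlorinated terminus blocking the SN2' pathway.

Step 18
Reactants: 22 β,γ-unsaturated 2-(trimethylsilyl)ethyl ester; 25 tert-butyl[(6,6-dichlorohex-5-en-2-yn-1-yl)oxy]dimethylsilane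
Product: 27 (Z)-chloroalkene enyne, via B-alkyl-9-BBN 26 (not isolated)
Conditions: 9-BBN, THF, rt; then 25, Pd2(dba)3 (cat.), Xantphos (cat.), KF, K3PO4, THF, 65 °C
Reagents that add atoms: none
Why: 9-BBN hydroborates only the terminal vinyl group (boron at C11), and in the B-alkyl Suzuki–Miyaura coupling zerovalent palladium inserts into the C–Cl bond trans to the chain of the 1,1-dichloroalkene, so the C11–C12 bond forms with the remaining chlorine cis to C14 (Z), the wide-bite-angle ligand holding back a second coupling.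

Step 19
Reactants: 27 (Z)-chloroalkene enyne
Product: 28 propargylic alcohol
Conditions: camphorsulfonic acid (cat.), MeOH/CH2Cl2 (1:1), 0 °C
Reagents that add atoms: none
Why: Acid-catalysed methanolysis removes the primary propargylic TBS ether much faster than the two secondary ones and leaves the silylethyl ester alone.

Step 20
Reactants: 28 propargylic alcohol
Product: 29 (Z)-alkenylstannane (Bu3Sn on C16)
Conditions: Bu3SnH, [Cp*RuCl]4 (cat.; Cp* = C5Me5), CH2Cl2, rt
Reagents that add atoms: tributyltin hydride, CCCC[SnH](CCCC)CCCC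
Why: Ruthenium-catalysed trans-hydrostannation of a propargylic alcohol places tin on the alkyne carbon next to the hydroxyl (hydrogen bond from OH to the Ru–Cl unit) and hydrogen anti to it at C15, which sets the C15=C16 geometry with C14 cis to tin.

Step 21
Reactants: 29 (Z)-alkenylstannane; 30 ethyl (Z)-3-iodoacrylate
Product: 32 bis-TBS 2-(trimethylsilyl)ethyl ester of the target, via hydroxy dienoate 31 (not isolated)
Conditions: Pd(PPh3)4 (cat.), CuO2C(C4H3S) (copper thiophene-2-carboxylate), DMF, rt; then pyridinium p-toluenesulfonate (cat.), CH2Cl2, rt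
Reagents that add atoms: none
Why: Copper-assisted Stille coupling joins C16 to C17 with retention at both alkenyl partners, and the (Z)-enoate so formed holds the C20 hydroxyl next to the ester, so lactonisation closes the six-membered pyranone while the less reactive alkenyl chloride stays untouched.

Step 22
Reactants: 32 bis-TBS 2-(trimethylsilyl)ethyl ester of the target
Product: 33 target acid CNP0180366.1
Conditions: Bu4NF, AcOH (1:1), THF, rt
Reagents that add atoms: none
Why: Fluoride-induced desilylation cleaves both TBS ethers and, by fragmentation of the 2-silylethyl group, the ester, the acetic acid buffer keeping the medium non-basic so that the doubly allylic C14 methylene and the dienyl lactone should not isomerise.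

**Compound list**

1 | 2-deoxy-D-glucose (2-deoxy-D-arabino-hexose, open-chain form written) | OC[C@@H](O)[C@@H](O)[C@H](O)CC=O | starting material
2 | 2-deoxy-D-arabino-hexono-1,5-lactone (formed in the flask, not isolated) | O=C1C[C@@H](O)[C@H](O)[C@@H](CO)O1 | intermediate
3 | 2-deoxy-D-arabino-hexono-1,4-lactone | O=C1C[C@@H](O)[C@@H]([C@H](O)CO)O1 | intermediate
4 | 2-deoxy-5,6-O-isopropylidene-D-arabino-hexono-1,4-lactone | O=C1C[C@@H](O)[C@@H]([C@H]2COC(C)(C)O2)O1 | intermediate
5 | 3-O-(tert-butyldimethylsilyl)-2-deoxy-5,6-O-isopropylidene-D-arabino-hexono-1,4-lactone | O=C1C[C@@H](O[Si](C)(C)C(C)(C)C)[C@@H]([C@H]2COC(C)(C)O2)O1 | intermediate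
6 | 3-O-TBS-2-deoxy-5,6-O-isopropylidene-D-arabino-hexofuranose (lactol, mixture of anomers) | OC1C[C@@H](O[Si](C)(C)C(C)(C)C)[C@@H]([C@H]2COC(C)(C)O2)O1 | intermediate
7 | ethyl (triphenylphosphoranylidene)acetate | CCOC(=O)C=P(c1ccccc1)(c1ccccc1)c1ccccc1 | starting material
8 | ethyl (E)-5-O-TBS-2,3,4-trideoxy-7,8-O-isopropylidene-D-arabino-oct-2-enoate (free 6-OH = C6 hydroxyl of the target chain) | CCOC(=O)/C=C/C[C@@H](O[Si](C)(C)C(C)(C)C)[C@H](O)[C@H]1COC(C)(C)O1 | intermediate
9 | (E)-allylic diol: 8 with CO2Et reduced to CH2OH (C11–OH and C6–OH free) | OC/C=C/C[C@@H](O[Si](C)(C)C(C)(C)C)[C@H](O)[C@H]1COC(C)(C)O1 | intermediate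
10 | (E)-allylic methyl carbonate: 9 with the C11 hydroxyl as OCO2Me; free C6 hydroxyl, C7 OTBS, C4/C5 acetonide with (4R)-dioxolane | CC1(C)OC[C@H]([C@@H](O)[C@@H](C/C=C/COC(=O)OC)O[Si](C)(C)C(C)(C)C)O1 | intermediate
11 | 2,5-trans 2-vinyltetrahydrofuran: ring O between C6 and C9; C6 bears the (4R)-2,2-dimethyl-1,3-dioxolan-4-yl group, C7 the OTBS group cis to it, C9 the vinyl group trans to both | CC1(C)OC[C@H]([C@H]2O[C@H](C=C)C[C@H]2O[Si](C)(C)C(C)(C)C)O1 | intermediate
12 | C4,C5-diol: 11 with the acetonide removed (ring configuration as in 11) | OC[C@@H](O)[C@H]1O[C@H](C=C)C[C@H]1O[Si](C)(C)C(C)(C)C | intermediate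
13 | tris-TBS ether: 12 silylated at C4–O and C5–O | CC(C)(C)[Si](C)(C)OC[C@@H](O[Si](C)(C)C(C)(C)C)[C@H]1O[C@H](C=C)C[C@H]1O[Si](C)(C)C(C)(C)C | intermediate
14 | C4 primary alcohol with C5 and C7 OTBS and C9 vinyl | OC[C@@H](O[Si](C)(C)C(C)(C)C)[C@H]1O[C@H](C=C)C[C@H]1O[Si](C)(C)C(C)(C)C | intermediate
15 | C4 aldehyde with C5 and C7 OTBS and C9 vinyl | O=C[C@@H](O[Si](C)(C)C(C)(C)C)[C@H]1O[C@H](C=C)C[C@H]1O[Si](C)(C)C(C)(C)C | intermediate
16 | ethyl 2-(triphenylphosphoranylidene)propanoate | CCOC(=O)C(C)=P(c1ccccc1)(c1ccccc1)c1ccccc1 | starting material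
17 | ethyl (E)-2-methylalk-2-enoate: C3(Me)=C4 with CO2Et on C3 trans to C5; C5, C7 OTBS; C9 vinyl | CCOC(=O)/C(C)=C/[C@@H](O[Si](C)(C)C(C)(C)C)[C@H]1O[C@H](C=C)C[C@H]1O[Si](C)(C)C(C)(C)C | intermediate
18 | (E)-2-methyl enoic acid corresponding to 17 | OC(=O)/C(C)=C/[C@@H](O[Si](C)(C)C(C)(C)C)[C@H]1O[C@H](C=C)C[C@H]1O[Si](C)(C)C(C)(C)C | intermediate
19 | acid chloride of 18 (formed in the flask, not isolated) | ClC(=O)/C(C)=C/[C@@H](O[Si](C)(C)C(C)(C)C)[C@H]1O[C@H](C=C)C[C@H]1O[Si](C)(C)C(C)(C)C | intermediate
20 | α,β-unsaturated diazomethyl ketone from 19 | [N-]=[N+]=CC(=O)/C(C)=C/[C@@H](O[Si](C)(C)C(C)(C)C)[C@H]1O[C@H](C=C)C[C@H]1O[Si](C)(C)C(C)(C)C | intermediate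
21 | vinylketene C1(=O)=C2H–C3(Me)=C4 (formed in the flask, not isolated) | O=C=C/C(C)=C/[C@@H](O[Si](C)(C)C(C)(C)C)[C@H]1O[C@H](C=C)C[C@H]1O[Si](C)(C)C(C)(C)C | intermediate
22 | 2-(trimethylsilyl)ethyl (E)-3-methylpent-3-enoate unit (C1–C5) on the C6–C9 ring; C5, C7 OTBS; C9 vinyl | C[Si](C)(C)CCOC(=O)C/C(C)=C/[C@@H](O[Si](C)(C)C(C)(C)C)[C@H]1O[C@H](C=C)C[C@H]1O[Si](C)(C)C(C)(C)C | intermediate
23 | tert-butyldimethyl(prop-2-yn-1-yloxy)silane | C#CCO[Si](C)(C)C(C)(C)C | starting material
24 | 1,1,3-trichloroprop-1-ene | ClCC=C(Cl)Cl | starting material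
25 | tert-butyl[(6,6-dichlorohex-5-en-2-yn-1-yl)oxy]dimethylsilane (C20, C16≡C15, C14, C13=C12Cl2) | CC(C)(C)[Si](C)(C)OCC#CCC=C(Cl)Cl | intermediate
26 | B-alkyl-9-BBN: 22 with C9–CH2CH2–B(9-borabicyclo[3.3.1]nonan-9-yl) (formed in the flask, not isolated) | C[Si](C)(C)CCOC(=O)C/C(C)=C/[C@@H](O[Si](C)(C)C(C)(C)C)[C@H]1O[C@H](CCB2C3CCCC2CCC3)C[C@H]1O[Si](C)(C)C(C)(C)C | intermediate
27 | (Z)-chloroalkene enyne: C9–C10–C11–C12(Cl)=C13–C14–C15≡C16–C20–OTBS; C5, C7 OTBS; silylethyl ester | C[Si](C)(C)CCOC(=O)C/C(C)=C/[C@@H](O[Si](C)(C)C(C)(C)C)[C@H]1O[C@H](CC/C(Cl)=C/CC#CCO[Si](C)(C)C(C)(C)C)C[C@H]1O[Si](C)(C)C(C)(C)C | intermediate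
28 | propargylic alcohol: 27 with free C20–OH | C[Si](C)(C)CCOC(=O)C/C(C)=C/[C@@H](O[Si](C)(C)C(C)(C)C)[C@H]1O[C@H](CC/C(Cl)=C/CC#CCO)C[C@H]1O[Si](C)(C)C(C)(C)C | intermediate
29 | (Z)-alkenylstannane: C15H=C16(SnBu3)–C20H2OH with C14 cis to tin | C[Si](C)(C)CCOC(=O)C/C(C)=C/[C@@H](O[Si](C)(C)C(C)(C)C)[C@H]1O[C@H](CC/C(Cl)=C/C/C=C(/CO)[Sn](CCCC)(CCCC)CCCC)C[C@H]1O[Si](C)(C)C(C)(C)C | intermediate
30 | ethyl (Z)-3-iodoacrylate | CCOC(=O)/C=C\I | starting material
31 | hydroxy (2Z,4E)-dienoate: C19(O)OEt–C18=C17–C16(C20H2OH)=C15 (formed in the flask, not isolated) | C[Si](C)(C)CCOC(=O)C/C(C)=C/[C@@H](O[Si](C)(C)C(C)(C)C)[C@H]1O[C@H](CC/C(Cl)=C/C/C=C(/CO)\C=C/C(=O)OCC)C[C@H]1O[Si](C)(C)C(C)(C)C | intermediate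
32 | protected target: C5, C7 bis-TBS ether and 2-(trimethylsilyl)ethyl ester of 33 | C[Si](C)(C)CCOC(=O)C/C(C)=C/[C@@H](O[Si](C)(C)C(C)(C)C)[C@H]1O[C@H](CC/C(Cl)=C/C/C=C2\C=CC(=O)OC2)C[C@H]1O[Si](C)(C)C(C)(C)C | intermediate
33 | (3E,5R)-5-hydroxy-5-{(2S,3R,5R)-3-hydroxy-5-[(3Z,6E)-3-chloro-6-(6-oxo-3,6-dihydro-2H-pyran-3-ylidene)hex-3-en-1-yl]oxolan-2-yl}-3-methylpent-3-enoic acid (5R,6S,7R,9R in chain numbering) | C/C(=C\[C@@H](O)[C@H]1O[C@H](CC/C(Cl)=C/C/C=C2\C=CC(=O)OC2)C[C@H]1O)CC(=O)O | target

**Step count**

Total step count: 22. Longest linear sequence: 21 steps (steps 1–16 and 18–22, from 1 to 33); fragment 25 is made in one step (step 17).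

**Steps most likely to fail**

Step 8. The ligand may not overrule the inherent facial preference of the substrate, so that the allyl complex leading to the 2,5-cis ring closes at a comparable rate (poor facial selectivity at C9). Fallback, setting out from lactol 6 and coming back at 11: methylenation (Ph3PCH3Br, KOt-Bu, THF, 0 °C) would give the hydroxy alkene F1. Its pent-4-en-1-ol unit (C6–OH, C9=C10) would be closed by cobalt-catalysed aerobic oxidative cyclisation under Mukaiyama conditions (bis(1-morpholinocarbamoyl-4,4-dimethylpentane-1,3-dionato)cobalt, O2, t-BuOOH, i-PrOH, 50 °C), a reaction that reliably gives 2,5-trans rings, to the tetrahydrofuranylmethanol F2. TEMPO/PhI(OAc)2 oxidation to the aldehyde F3 and a second methylenation at −78 °C would rejoin the route at 11.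

Step 16. Material may be lost through dimerisation of the vinylketene, conjugation of the β,γ-alkene under the amine, or cycloaddition of the diazo group during the rearrangement. Fallback, setting out from enoate 17 and coming back at 22: i-Bu2AlH reduction (CH2Cl2, −78 °C) would give the allylic alcohol F4. Acylation with 4-nitrophenyl 2-(trimethylsilyl)ethyl carbonate (DMAP, CH2Cl2) would give the mixed allylic carbonate F5. Palladium-catalysed decarboxylative carbonylation (Pd(OAc)2, PPh3, CO 10 bar, toluene, 50 °C), in which the alkoxide released on ionisation captures the acyl-palladium formed at the primary allyl terminus, would then deliver 22.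

Step 22. Deprotonation at the doubly allylic C14 by fluoride or by the alkoxides formed could move the C15=C16 bond into full conjugation, or the lactone could be opened. Fallback, setting out from 27 and coming back at 33: all silicon groups would be removed with Bu4NF in THF before the lactone exists, giving the trihydroxy acid F6. Ruthenium-catalysed trans-hydrostannation as in step 20 would give the alkenylstannane F7. Stille coupling with 30 as in step 21 and lactonisation of the hydroxy ethyl ester F8 would give 33 directly, so the pyranone never meets fluoride.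

**Further compounds**

F1 | step 8 | hydroxy alkene: 4-O-TBS-1,2,3-trideoxy-6,7-O-isopropylidene-D-arabino-hept-1-enitol (free 5-OH = C6 hydroxyl) | C=CC[C@@H](O[Si](C)(C)C(C)(C)C)[C@H](O)[C@H]1COC(C)(C)O1
F2 | step 8 | 2,5-trans tetrahydrofuranylmethanol: 11 with CH2OH in place of vinyl at C9 | CC1(C)OC[C@H]([C@H]2O[C@H](CO)C[C@H]2O[Si](C)(C)C(C)(C)C)O1
F3 | step 8 | aldehyde: 11 with CHO in place of vinyl at C9 | CC1(C)OC[C@H]([C@H]2O[C@H](C=O)C[C@H]2O[Si](C)(C)C(C)(C)C)O1
F4 | step 16 | allylic alcohol: 17 with CO2Et reduced to CH2OH | OC/C(C)=C/[C@@H](O[Si](C)(C)C(C)(C)C)[C@H]1O[C@H](C=C)C[C@H]1O[Si](C)(C)C(C)(C)C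
F5 | step 16 | mixed allylic 2-(trimethylsilyl)ethyl carbonate of F4 | C[Si](C)(C)CCOC(=O)OC/C(C)=C/[C@@H](O[Si](C)(C)C(C)(C)C)[C@H]1O[C@H](C=C)C[C@H]1O[Si](C)(C)C(C)(C)C
F6 | step 22 | trihydroxy acid: 27 with all silicon groups removed | OC(=O)C/C(C)=C/[C@@H](O)[C@H]1O[C@H](CC/C(Cl)=C/CC#CCO)C[C@H]1O
F7 | step 22 | alkenylstannane: F6 with C15H=C16(SnBu3), C14 cis to tin | OC(=O)C/C(C)=C/[C@@H](O)[C@H]1O[C@H](CC/C(Cl)=C/C/C=C(/CO)[Sn](CCCC)(CCCC)CCCC)C[C@H]1O
F8 | step 22 | hydroxy ethyl ester: unprotected (2Z,4E)-dienoate before lactonisation | OC(=O)C/C(C)=C/[C@@H](O)[C@H]1O[C@H](CC/C(Cl)=C/C/C=C(/CO)\C=C/C(=O)OCC)C[C@H]1O
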